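**Plan**

- Retrosynthesis: the veratrate (C6–O acyl bond), the 8,9-epoxide (back to a C8=C9 alkene) and the C6 carbinol (back to a ketone) are removed first. The cyclopentane is then cut at C1–C2 and C4–C5, giving 3,6-dimethylcyclohepta-2,5-dienone and a C2–C4 fragment that already carries the isopropyl ketone and the acetate.
- Enabling feature: the C6 oxygen sits next to ring-fusion C5 and 1,3 to quaternary C1, so a C6 ketone turns C5=C1 of the seven-membered ring into an enone (C1 acceptor, C5 latent enolate). In the five-membered ring, C2 (acyloxy-bearing) and C4 (tertiary carbinol) are the radical end and the carbonyl end of a 1,3-dipole equivalent.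
- Forward: the seven-membered ring is made first (Birch reduction, cyclopropanation and one-carbon ring expansion of 2,5-dimethylphenol); the side fragment comes from 3-methylbutan-2-one and glyoxylic acid. A reductive radical/aldol [3+2] annulation closes the five-membered ring; C6 reduction, epoxidation and veratroylation finish.
- Stereochemistry: C1/C2 from the chiral nickel catalyst of the annulation, C4/C5 from the equilibrating zinc aldolate, C6 from chelation-controlled hydride addition, C8/C9 from the C6–OH-directed epoxidation.
- Helpers: aryl silyl ether (Birch handle), cyclopropane (ring-expansion carbon), N-acyloxyphthalimide carboxyl (radical trigger, lost as CO2), C6 ketone (activator, reduced in step 10).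

Key step: step 9

Remark: positions are numbered as in daucane (C1 angular carbon with CH3-15; C2–C4 in the five-membered ring, isopropyl on C4; C5 ring fusion; C6–C10 in the seven-membered ring, CH3-14 on C8), and β is the face of CH3-15. Compounds 4–6 and 10–12 are racemic, which does not matter because their stereocentres are destroyed before or in step 9.

Step 1
Reactants: 1 2,5-dimethylphenol
Product: 2 tert-butyl(2,5-dimethylphenoxy)dimethylsilane
Conditions: TBSCl, imidazole, DMF, rt
Reagents that add atoms: tert-butyldimethylsilyl chloride, CC(C)(C)[Si](C)(C)Cl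
Why: Silylation of the phenol gives an aryl silyl ether that survives dissolving-metal reduction and later surfaces as a regiodefined silyl enol ether; no stereocentre is formed.

Step 2
Reactants: 2 tert-butyl(2,5-dimethylphenoxy)dimethylsilane
Product: 3 tert-butyl[(2,5-dimethylcyclohexa-1,4-dien-1-yl)oxy]dimethylsilane
Conditions: Li, NH3 (l), THF, t-BuOH, −78 °C; solid NH4Cl
Reagents that add atoms: none
Why: Birch reduction protonates the two unsubstituted ring positions that are para to each other, so the oxygen and both methyl groups stay on sp2 carbons and the 1,4-diene with a tetrasubstituted silyl enol ether should result; no stereocentre is formed.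

Step 3
Reactants: 3 tert-butyl[(2,5-dimethylcyclohexa-1,4-dien-1-yl)oxy]dimethylsilane
Product: 4 tert-butyl[(3,6-dimethylbicyclo[4.1.0]hept-3-en-1-yl)oxy]dimethylsilane (racemic)
Conditions: Et2Zn, CH2I2, CH2Cl2, 0 °C
Reagents that add atoms: diiodomethane, ICI
Why: Simmons–Smith cyclopropanation with the diethylzinc-derived carbenoid should attack the electron-rich silyl enol ether much faster than the isolated trisubstituted alkene; the cis ring fusion is the only one possible.

Step 4
Reactants: 4 tert-butyl[(3,6-dimethylbicyclo[4.1.0]hept-3-en-1-yl)oxy]dimethylsilane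
Product: 5 3,6-dimethylbicyclo[4.1.0]hept-3-en-1-ol (racemic)
Conditions: TBAF, AcOH, THF, 0 °C
Reagents that add atoms: none
Why: Fluoride cleavage of the silyl ether, buffered with acetic acid so that base does not open the strained ring, liberates the cyclopropanol needed for the oxidative ring expansion.

Step 5
Reactants: 5 3,6-dimethylbicyclo[4.1.0]hept-3-en-1-ol
Product: 7 3,6-dimethylcyclohepta-2,5-dien-1-one (fragment A), via beta-chloro ketone 6 (not isolated)
Conditions: FeCl3 (2.2 equiv), DMF, 0 °C; then NaOAc, MeOH, rt
Reagents that add atoms: none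
Why: Oxidative ring expansion of a cyclopropanol, in which trivalent iron oxidises the alkoxide, β-scission of the internal bond gives the tertiary β-keto radical, chlorine transfer gives 6, and acetate-mediated E1cB loss of HCl places the new double bond in conjugation (C5=C1) while the C8=C9 alkene stays where the Birch reduction put it.

Step 6
Reactants: 8 3-methylbutan-2-one, 9 glyoxylic acid
Product: 10 2-hydroxy-5-methyl-4-oxohexanoic acid (racemic)
Conditions: KOH, H2O/MeOH, 0 °C; then HCl to pH 2
Reagents that add atoms: none
Why: Crossed aldol addition of the methyl-side enolate to the non-enolisable, highly electrophilic aldehyde of glyoxylate; the new carbinol centre is racemic and is erased in step 9.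

Step 7
Reactants: 10 2-hydroxy-5-methyl-4-oxohexanoic acid
Product: 11 2-acetoxy-5-methyl-4-oxohexanoic acid (racemic)
Conditions: AcCl (neat), 0 °C to rt; then THF/H2O
Reagents that add atoms: acetyl chloride, CC(Cl)=O
Why: Base-free O-acetylation of the α-hydroxy acid installs the future C2 acetate without β-elimination of the β-acyloxy ketone.

Step 8
Reactants: 11 2-acetoxy-5-methyl-4-oxohexanoic acid
Product: 12 1,3-dioxoisoindolin-2-yl 2-acetoxy-5-methyl-4-oxohexanoate (fragment B, racemic)
Conditions: N-hydroxyphthalimide, DIC, DMAP (cat.), CH2Cl2, 0 °C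
Reagents that add atoms: N-hydroxyphthalimide, ON1C(=O)c2ccccc2C1=O
Why: Carbodiimide esterification gives the redox-active ester that serves as the reductive trigger for the α-acetoxyalkyl radical.

Step 9
Reactants: 7 3,6-dimethylcyclohepta-2,5-dien-1-one, 12 1,3-dioxoisoindolin-2-yl 2-acetoxy-5-methyl-4-oxohexanoate
Product: 15 (1S,2S,4S,5S)-2-acetoxy-4-hydroxydauc-8-en-6-one (trans-fused; 1β-CH3, 2β-OAc, 4β-OH, 4α-isopropyl, 5α-H), via acetoxyalkyl radical 13 (not isolated), via zinc enolate 14 (not isolated)
Conditions: NiCl2·dme (cat.), chiral bis(oxazoline) ligand (cat.; for example Ph-BOX, the enantiomer that gives the (1S) centre to be chosen on a model enone), Zn dust, LiCl, DMA/THF, 0 °C to rt; aq NH4Cl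
Reagents that add atoms: none
Why: Proposed new method: zinc and low-valent nickel reduce the N-acyloxyphthalimide, which loses CO2 and phthalimide anion to give the nucleophilic α-acetoxyalkyl radical 13; this is captured by the oxa-allylnickel complex of enone 7 that carries the chiral bis(oxazoline), and reductive elimination forges C1–C2 at the β-carbon and leaves, after transmetalation, the zinc enolate 14 located only at C5, which adds to the pendant isopropyl ketone in a 5-(enolexo)-exo-trig aldol closure of the cyclopentane. The closest known reaction types are the nickel/zinc decarboxylative Giese addition of redox-active esters to enones, nickel-catalysed reductive conjugate addition through allylnickel intermediates, nickel/bis(oxazoline) enantioconvergent couplings of α-oxygenated alkyl radicals, and conjugate addition followed by zinc-enolate aldol cyclisation; what is new is their combination on a β,β-disubstituted enone. C1 (quaternary) and C2 are set together in the ligand-controlled C–C bond formation, in which the smallest substituent of the radical carbon (H) should lie over the ring so that the acetoxy group ends syn to CH3-15. C4 and C5 are set in the aldol, which is reversible at the zinc aldolate stage and should settle on the trans-fused isomer with 4-OH chelated to the C6 carbonyl and syn to the acetoxy group, and with the isopropyl group on the face opposite CH3-15. The step needs chemoselectivity for the enone β-carbon over the isolated C8=C9 alkene (the radical is nucleophilic and the enone is nickel-bound), an enolate at C5 and not at C7 (it arises by radical–polar crossover and not by deprotonation, so the skipped diene is not isomerised), and survival of the acetate (non-basic medium; after the aldol the acetoxy group is no longer β to a ketone).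

Step 10
Reactants: 15 (1S,2S,4S,5S)-2-acetoxy-4-hydroxydauc-8-en-6-one
Product: 16 (1S,2S,4S,5R,6S)-4,6-dihydroxydauc-8-en-2-yl acetate (6β-OH)
Conditions: Et2BOMe, THF/MeOH, −78 °C; NaBH4; then repeated evaporation from MeOH
Reagents that add atoms: none
Why: Narasaka–Prasad reduction, in which the boron chelate between 4-OH and the C6 carbonyl activates only this ketone and fixes its conformation, so that external hydride should attack the face turned away from quaternary C1 and give the 6β-alcohol (syn to 4-OH, H-6 cis to H-5) with the acetate untouched.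

Step 11
Reactants: 16 (1S,2S,4S,5R,6S)-4,6-dihydroxydauc-8-en-2-yl acetate
Product: 17 (1S,2S,4S,5R,6S,8R,9S)-8,9-epoxy-4,6-dihydroxydaucan-2-yl acetate (8β,9β-epoxide)
Conditions: VO(acac)2 (cat.), t-BuOOH, CH2Cl2, 0 °C to rt
Reagents that add atoms: tert-butyl hydroperoxide, CC(C)(C)OO
Why: Vanadium-catalysed hydroxyl-directed epoxidation, in which the homoallylic 6β-OH binds the vanadium peroxide and delivers oxygen to the C8=C9 alkene on its own face, setting C8 and C9.

Step 12
Reactants: 17 (1S,2S,4S,5R,6S,8R,9S)-8,9-epoxy-4,6-dihydroxydaucan-2-yl acetate, 18 3,4-dimethoxybenzoyl chloride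
Product: 19 (1S,2S,4S,5R,6S,8R,9S)-2-acetoxy-8,9-epoxy-4-hydroxydaucan-6-yl 3,4-dimethoxybenzoate (CNP0330776.1)
Conditions: Et3N, DMAP, CH2Cl2, 0 °C to rt
Reagents that add atoms: none
Why: DMAP-catalysed acylation esterifies the only secondary alcohol, while the tertiary 4-OH and the epoxide are inert under these basic conditions; no stereocentre is touched.

**Compound list**

1 | 2,5-dimethylphenol | Cc1ccc(C)c(O)c1 | starting material
2 | tert-butyl(2,5-dimethylphenoxy)dimethylsilane | Cc1ccc(C)c(O[Si](C)(C)C(C)(C)C)c1 | intermediate
3 | tert-butyl[(2,5-dimethylcyclohexa-1,4-dien-1-yl)oxy]dimethylsilane | CC1=C(O[Si](C)(C)C(C)(C)C)CC(C)=CC1 | intermediate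
4 | tert-butyl[(3,6-dimethylbicyclo[4.1.0]hept-3-en-1-yl)oxy]dimethylsilane (racemic, cis-fused) | CC12CC=C(C)CC1(O[Si](C)(C)C(C)(C)C)C2 | intermediate
5 | 3,6-dimethylbicyclo[4.1.0]hept-3-en-1-ol (racemic, cis-fused) | CC12CC=C(C)CC1(O)C2 | intermediate
6 | 3-chloro-3,6-dimethylcyclohept-5-en-1-one (racemic, formed in situ) | CC1(Cl)CC=C(C)CC(=O)C1 | intermediate
7 | 3,6-dimethylcyclohepta-2,5-dien-1-one (fragment A) | CC1=CC(=O)CC(C)=CC1 | intermediate
8 | 3-methylbutan-2-one | CC(C)C(C)=O | starting material
9 | glyoxylic acid | O=CC(=O)O | starting material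
10 | 2-hydroxy-5-methyl-4-oxohexanoic acid (racemic) | CC(C)C(=O)CC(O)C(=O)O | intermediate
11 | 2-acetoxy-5-methyl-4-oxohexanoic acid (racemic) | CC(C)C(=O)CC(OC(C)=O)C(=O)O | intermediate
12 | 1,3-dioxoisoindolin-2-yl 2-acetoxy-5-methyl-4-oxohexanoate (fragment B, racemic) | CC(C)C(=O)CC(OC(C)=O)C(=O)ON1C(=O)c2ccccc2C1=O | intermediate
13 | 1-acetoxy-4-methyl-3-oxopentyl radical (formed in situ) | CC(C)C(=O)C[CH]OC(C)=O | intermediate
14 | chlorozinc C5=C6 enolate of (3S)-3-[(1S)-1-acetoxy-4-methyl-3-oxopentyl]-3,6-dimethylcyclohept-5-en-1-one (formed in situ) | CC(=O)O[C@@H](CC(=O)C(C)C)[C@@]1(C)CC=C(C)CC(O[Zn]Cl)=C1 | intermediate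
15 | (1S,2S,4S,5S)-2-acetoxy-4-hydroxydauc-8-en-6-one | O=C1CC(C)=CC[C@]2(C)[C@@H](OC(C)=O)C[C@](O)(C(C)C)[C@@H]12 | intermediate
16 | (1S,2S,4S,5R,6S)-4,6-dihydroxydauc-8-en-2-yl acetate | O[C@H]1CC(C)=CC[C@]2(C)[C@@H](OC(C)=O)C[C@](O)(C(C)C)[C@@H]12 | intermediate
17 | (1S,2S,4S,5R,6S,8R,9S)-8,9-epoxy-4,6-dihydroxydaucan-2-yl acetate | O[C@H]1C[C@@]2(C)O[C@H]2C[C@]2(C)[C@@H](OC(C)=O)C[C@](O)(C(C)C)[C@@H]12 | intermediate
18 | 3,4-dimethoxybenzoyl chloride | COc1ccc(C(=O)Cl)cc1OC | starting material
19 | (1S,2S,4S,5R,6S,8R,9S)-2-acetoxy-8,9-epoxy-4-hydroxydaucan-6-yl 3,4-dimethoxybenzoate | COc1ccc(C(=O)O[C@H]2C[C@@]3(C)O[C@H]3C[C@]3(C)[C@@H](OC(C)=O)C[C@](O)(C(C)C)[C@@H]23)cc1OC | target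

**Step count and risks**

Total: 12 steps. Longest linear sequence: 9 steps (1–5, 9–12); fragment B takes 3 steps (6–8).

Risk 1, step 9. The union at the hindered β-carbon may be slow, ligand control at C1/C2 may erode if radical 13 adds outside the nickel coordination sphere, and the aldol may close in the cis-fused sense. The fallback makes the two bonds one after the other with known reaction types. From 7, copper-catalysed enantioselective conjugate boration (B2pin2, CuCl, NaOt-Bu, chiral bisphosphine, MeOH, THF) should give the tertiary boronic ester (3R)-3,6-dimethyl-3-(pinacolboryl)cyclohept-5-en-1-one F1. Ketalisation (ethylene glycol, PPTS) gives the dioxolane ketal F2. Lithiation–borylation follows, using the (+)-sparteine-complexed lithio derivative of 2-(2-isopropyl-1,3-dioxolan-2-yl)ethyl N,N-diisopropylcarbamate (s-BuLi, Et2O, −78 °C; then MgBr2·OEt2, warm); the Matteson-type 1,2-shift proceeds with retention at C1 and reagent control at C2 and gives the secondary boronic ester F3. Oxidation (NaBO3·4H2O) gives the C2 alcohol F4, and acetylation (Ac2O, DMAP, pyridine) the acetate F5. Mild hydrolysis of both ketals (PPTS, wet acetone) gives the diketone (3S)-3-[(1S)-1-acetoxy-4-methyl-3-oxopentyl]-3,6-dimethylcyclohept-5-en-1-one F6. A reversible magnesium-mediated aldol cyclisation (MgBr2·OEt2, i-Pr2NEt, CH2Cl2) closes the five-membered ring and returns to 15.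

Risk 2, step 5. The C8=C9 double bond may migrate into conjugation during the acetate-induced elimination, and FeCl3 may chlorinate the alkene. The fallback avoids both the oxidant and the base. From 3, dibromocarbene addition to the silyl enol ether (CHBr3, KOt-Bu, pentane, −20 °C) gives the dibromocyclopropane F7. Fluoride-triggered ring opening (TBAF, THF, −20 °C) gives 2-bromo-3,6-dimethylcyclohepta-2,5-dien-1-one F8. Hydrodebromination under neutral conditions (Bu3SnH, Pd(PPh3)4 as source of zerovalent palladium, THF) returns to 7.

Risk 3, step 10. Facial selectivity of hydride addition at C6 may be poor, because the α-isopropyl group can hinder attack on the chelate. The fallback makes the wrong epimer on purpose and inverts it. From 15, intramolecular hydride delivery from the 4β-alkoxyborohydride (Me4NBH(OAc)3, MeCN/AcOH, −20 °C; Evans–Saksena reduction) should give the 6α-alcohol F9. Mitsunobu inversion with chloroacetic acid (PPh3, DIAD, toluene) gives the 6β-chloroacetate F10. Selective removal of the chloroacetate in the presence of the acetate (thiourea, NaHCO3, EtOH) returns to 16.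

Further compounds
F1 | step 9 | (3R)-3,6-dimethyl-3-(4,4,5,5-tetramethyl-1,3,2-dioxaborolan-2-yl)cyclohept-5-en-1-one | O=C1CC(C)=CC[C@](C)(B2OC(C)(C)C(C)(C)O2)C1
F2 | step 9 | ethylene glycol ketal of F1 | CC1=CC[C@](C)(B2OC(C)(C)C(C)(C)O2)CC3(C1)OCCO3
F3 | step 9 | secondary pinacol boronic ester with C1–C2 formed (boron on C2; C4 and C6 as dioxolane ketals) | CC1(C)OB(OC1(C)C)[C@@H](CC2(OCCO2)C(C)C)[C@@]3(C)CC=C(C)CC4(C3)OCCO4
F4 | step 9 | C2 alcohol from oxidation of F3 | O[C@@H](CC1(OCCO1)C(C)C)[C@@]2(C)CC=C(C)CC3(C2)OCCO3
F5 | step 9 | C2 acetate of F4 | CC(=O)O[C@@H](CC1(OCCO1)C(C)C)[C@@]2(C)CC=C(C)CC3(C2)OCCO3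
F6 | step 9 | (3S)-3-[(1S)-1-acetoxy-4-methyl-3-oxopentyl]-3,6-dimethylcyclohept-5-en-1-one | CC(=O)O[C@@H](CC(=O)C(C)C)[C@@]1(C)CC=C(C)CC(=O)C1
F7 | step 5 | tert-butyl[(7,7-dibromo-3,6-dimethylbicyclo[4.1.0]hept-3-en-1-yl)oxy]dimethylsilane (racemic) | CC12CC=C(C)CC1(O[Si](C)(C)C(C)(C)C)C2(Br)Br
F8 | step 5 | 2-bromo-3,6-dimethylcyclohepta-2,5-dien-1-one | CC1=C(Br)C(=O)CC(C)=CC1
F9 | step 10 | (1S,2S,4S,5R,6R)-4,6-dihydroxydauc-8-en-2-yl acetate (6α-OH) | O[C@@H]1CC(C)=CC[C@]2(C)[C@@H](OC(C)=O)C[C@](O)(C(C)C)[C@@H]12
F10 | step 10 | (1S,2S,4S,5R,6S)-2-acetoxy-4-hydroxydauc-8-en-6-yl chloroacetate | O=C(CCl)O[C@H]1CC(C)=CC[C@]2(C)[C@@H](OC(C)=O)C[C@](O)(C(C)C)[C@@H]12
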